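**Plan**
- Retrosynthesis: the C6 angelate ester is cut first, then the C4–C5 bond of the carbocycle. Next come C6–C7 (aldol), the two C11–CH3 bonds (Grignard) and C7=C8 (olefination). This leads back to (S)-citronellal, an acetate unit, acrolein and angelic acid.
- Enabling feature (germacrane numbering): the tertiary carbinol C4 (C(CH3)OH) and the secondary carbinol C5 (CHOH) are direct neighbours on the same face of the cyclodecane ring. This 1,2-diol maps onto a C4 methyl ketone and a C5 aldehyde joined reductively.
- Forward: the open chain C5–C6–C7–C8–C9–C10–C1–C2–C3–C4 is built first. The isopropylidene end of citronellal is shifted to an isopropenyl group, so one ozonolysis later unmasks both the C4 ketone and, from the acrolein vinyl group, the C5 aldehyde.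
- Rings: a six-membered 6,11-dioxasilinane (protecting and pre-organising) is made before the SmI2 closure of C4–C5, the only carbocycle-forming event. A 4,5-dioxolane then leaves the C6 hydroxyl as the only one that can be acylated.
- Stereochemistry: C10 comes from (S)-citronellal, and C6 and C7 from a syn-aldol directed by (R)-4-benzyl-2-oxazolidinone. C4 and C5 arise in the ring closure under control of C6 and the samarium bridge. The Z-alkene comes from angelic acid.

Key step: step 12

Assumption: germacrane numbering is used for all intermediates, and the allylic chloride of step 3 is carried as a mixture at its chlorine-bearing carbon, because step 4 erases that centre.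

**Step 1**
Reactants: 1 (S)-citronellal; 2 trimethyl phosphonoacetate
Product: 3 methyl (2E,5S)-5,9-dimethyldeca-2,8-dienoate
Conditions: LiCl, DBU, MeCN, 0 °C to rt
Reagents that add atoms: none
Why: Horner–Wadsworth–Emmons olefination under Masamune–Roush conditions adds C7 and C11 as an E-enoate, and the C10 centre is beta to the aldehyde and cannot epimerise.

**Step 2**
Reactants: 3 methyl (2E,5S)-5,9-dimethyldeca-2,8-dienoate
Product: 4 methyl (5R)-5,9-dimethyldec-8-enoate (same spatial arrangement; the descriptor changes only through the priority rules)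
Conditions: Mg turnings, MeOH, 0 °C to rt
Reagents that add atoms: none
Why: Dissolving-metal conjugate reduction (Mg in MeOH) transfers electrons only to the conjugated enoate, so the isolated trisubstituted alkene should remain.

**Step 3**
Reactants: 4 methyl (5R)-5,9-dimethyldec-8-enoate
Product: 5 methyl (5R)-8-chloro-5,9-dimethyldec-9-enoate (both C8 epimers)
Conditions: NCS (1.1 equiv), PhSeCl (5 mol %), CH2Cl2, rt
Reagents that add atoms: N-chlorosuccinimide, O=C1CCC(=O)N1Cl
Why: Selenium-catalysed ene-type allylic chlorination attacks the electron-rich 2-methylalk-2-ene terminus and moves the double bond to the isopropenyl position, and the new C–Cl centre is uncontrolled and irrelevant.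

**Step 4**
Reactants: 5 methyl (5R)-8-chloro-5,9-dimethyldec-9-enoate
Product: 6 methyl (5S)-5,9-dimethyldec-9-enoate
Conditions: Pd(OAc)2 (5 mol %), PBu3 (20 mol %), HCO2H, Et3N, THF, reflux
Reagents that add atoms: none
Why: In the Tsuji formate hydrogenolysis, zerovalent palladium ionises the allylic chloride, and after formate exchange and loss of CO2 the hydride goes to the more substituted allyl terminus, leaving the 1,1-disubstituted alkene.

**Step 5**
Reactants: 6 methyl (5S)-5,9-dimethyldec-9-enoate
Product: 7 (5S)-5,9-dimethyldec-9-enoic acid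
Conditions: LiOH, THF/MeOH/H2O, rt; then 1 M HCl
Reagents that add atoms: lithium hydroxide, [Li+].[OH-]
Why: Plain ester saponification, in which neither the alkene nor the remote stereocentre is affected.

**Step 6**
Reactants: 7 (5S)-5,9-dimethyldec-9-enoic acid; 8 (R)-4-benzyl-2-oxazolidinone
Product: 10 (4R)-4-benzyl-3-[(5S)-5,9-dimethyldec-9-enoyl]-1,3-oxazolidin-2-one, via mixed pivalic anhydride 9 (not isolated)
Conditions: PivCl, Et3N, THF, −20 °C; then LiCl, 8, −20 °C to rt
Reagents that add atoms: none
Why: Mixed-anhydride N-acylation of the oxazolidinone, in which the nucleophile attacks the unhindered acyl carbon of 9 rather than the pivaloyl carbon.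

**Step 7**
Reactants: 10 (4R)-4-benzyl-3-[(5S)-5,9-dimethyldec-9-enoyl]-1,3-oxazolidin-2-one; 11 acrolein
Product: 14 (4R)-4-benzyl-3-{(2R,5S)-2-[(1S)-1-hydroxyprop-2-en-1-yl]-5,9-dimethyldec-9-enoyl}-1,3-oxazolidin-2-one, via Z-boron enolate 12 (not isolated), via boron aldolate 13 (not isolated)
Conditions: Bu2BOTf, Et3N, CH2Cl2, −78 to 0 °C; 11, −78 to 0 °C; then H2O2, MeOH, pH 7 buffer, 0 °C
Reagents that add atoms: none
Why: In this Evans syn-aldol, Z-enolate 12 adds 1,2 to acrolein through a Zimmerman–Traxler chair whose open face is fixed by the benzyl group of the auxiliary, which sets C7 and C6 in the syn relationship and absolute sense of the target.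

**Step 8**
Reactants: 14 syn-aldol adduct
Product: 15 methyl (2R,5S)-2-[(1S)-1-hydroxyprop-2-en-1-yl]-5,9-dimethyldec-9-enoate
Conditions: NaOMe (1.1 equiv), MeOH/CH2Cl2, −20 °C; aq. NH4Cl
Reagents that add atoms: sodium methoxide, [Na+].[O-]C
Why: Methanolysis (transesterification) of the imide at the exocyclic carbonyl releases the auxiliary, and the low temperature and short contact should outrun retro-aldol cleavage and C7 epimerisation.

**Step 9**
Reactants: 15 methyl (2R,5S)-2-[(1S)-1-hydroxyprop-2-en-1-yl]-5,9-dimethyldec-9-enoate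
Product: 16 (3S,4R,7S)-4-(2-hydroxypropan-2-yl)-7,11-dimethyldodeca-1,11-dien-3-ol
Conditions: MeMgBr (6 equiv), THF, 0 °C to rt; aqueous work-up
Reagents that add atoms: methylmagnesium bromide, C[Mg]Br
Why: Double Grignard addition to the ester, after deprotonation of the C6 hydroxyl, installs both C11 methyl groups and the tertiary carbinol without touching a stereocentre.

**Step 10**
Reactants: 16 (3S,4R,7S)-4-(2-hydroxypropan-2-yl)-7,11-dimethyldodeca-1,11-dien-3-ol
Product: 17 (5R,6S)-2,2-di-tert-butyl-5-[(3S)-3,7-dimethyloct-7-en-1-yl]-6-ethenyl-4,4-dimethyl-1,3,2-dioxasilinane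
Conditions: tBu2Si(OTf)2, 2,6-lutidine, CH2Cl2, 0 °C to rt
Reagents that add atoms: di-tert-butylsilyl bis(trifluoromethanesulfonate), CC(C)(C)[Si](OS(=O)(=O)C(F)(F)F)(OS(=O)(=O)C(F)(F)F)C(C)(C)C
Why: In this cyclic silylene protection of a 1,3-diol, the bis-triflate silylates the secondary allylic hydroxyl first and the second Si–O bond forms intramolecularly, which is what lets the tertiary C11 hydroxyl take part.

**Step 11**
Reactants: 17 silylene bis-alkene
Product: 19 (4R,5R)-2,2-di-tert-butyl-6,6-dimethyl-5-[(3S)-3-methyl-7-oxooctyl]-1,3,2-dioxasilinane-4-carbaldehyde (C5 aldehyde, C4 methyl ketone), via bis-ozonide 18 (not isolated)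
Conditions: O3, CH2Cl2, −78 °C; then PPh3, −78 °C to rt
Reagents that add atoms: ozone, [O-][O+]=O
Why: Ozonolysis with reductive work-up cleaves the vinyl and the isopropenyl group in one operation, and the neutral conditions should leave the epimerisable C6 centre next to the new aldehyde intact.

**Step 12**
Reactants: 19 keto aldehyde
Product: 21 (4R,5S,6R,7R,10S)-6,11-O-(di-tert-butylsilanediyl)germacrane-4,5,6,11-tetraol (ten-membered ring, cis-4,5-diol, O5 trans to O6), via samarium diolate 20 (not isolated)
Conditions: SmI2 (5 equiv), THF, rt, Ar, 19 added by syringe pump over 12 h (final ca. 1 mM); then aq. NaHCO3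
Reagents that add atoms: none
Why: SmI2 reduces the C5 aldehyde first; its trivalent samarium ketyl binds the C4 ketone oxygen, the C4–C5 bond forms inside this oxygen-bridged array, and a second electron gives diolate 20, which is hydrolysed on work-up. The closest known reaction type is the SmI2 pinacol cyclisation of keto aldehydes to cis-1,2-diols, well established for five- to eight-membered and for large rings, while ten-membered 1,2-diols have been closed by the low-valent titanium variant, so only the ring size is extrapolated. The cyclodecane closes end to end, formally by 10-exo-trig attack of the C5 ketyl carbon on the C4 carbonyl carbon under slow-addition high dilution, and the dioxasilinane chair helps: an axial C6 substituent would clash with the axial C11 methyl and a tert-butyl group, so the formyl group sits equatorial and the C7 chain axial, which locks C5–C6–C7–C8 gauche and excludes the extended rotamer. C5 is controlled by C6: the ketyl C–O bond should lie anti to the C6–O bond (dipole repulsion, no chelation by the hindered silyl ether oxygen) and the chain reaches only the face turned towards the axial C7 substituent, which leads to 5S with O5 trans to O6. C4 is controlled by the samarium bridge: with O4 and O5 held on the same side of the new bond, the C15 methyl group should take the place next to C5–H rather than next to C6, which leads to 4R and the cis-diol. The step needs cyclisation to outrun aldehyde dimerisation, simple reduction and reductive loss of the alpha-oxygen; a low stationary concentration, the absence of a proton source and of HMPA, and the poor leaving-group ability of the silylene oxygen should secure this.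

**Step 13**
Reactants: 21 cis-4,5-diol
Product: 22 4,5-O-isopropylidene derivative of 21
Conditions: Me2C(OMe)2, pyridinium p-toluenesulfonate (cat.), CH2Cl2, rt
Reagents that add atoms: 2,2-dimethoxypropane, COC(C)(C)OC
Why: Acid-catalysed transketalisation turns the cis-1,2-diol into a five-membered dioxolane, and the silylene tolerates the weak acid.

**Step 14**
Reactants: 22 acetonide silylene
Product: 23 (4R,5S,6R,7R,10S)-4,5-O-isopropylidenegermacrane-4,5,6,11-tetraol (free C6 and C11 hydroxyls)
Conditions: HF·pyridine, excess pyridine, THF, 0 °C to rt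
Reagents that add atoms: none
Why: Fluoride-driven Si–O cleavage, the standard removal of a di-tert-butylsilylene, frees O6 and O11 while the pyridine buffer keeps the medium too weakly acidic to open the dioxolane.

**Step 15**
Reactants: 23 6,11-diol acetonide; 24 angelic acid [(Z)-2-methylbut-2-enoic acid]
Product: 26 6-O-angeloyl derivative of 23, via angelic trichlorobenzoic anhydride 25 (not isolated)
Conditions: 24, 2,4,6-Cl3C6H2COCl, Et3N, toluene, rt; then 23, toluene, 80 °C
Reagents that add atoms: none
Why: Yamaguchi-type mixed-anhydride esterification without a nucleophilic catalyst transfers the angeloyl group without Z-to-E isomerisation, and only the secondary C6 hydroxyl can react because C11–OH is tertiary and O4/O5 are tied up in the acetonide.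

**Step 16**
Reactants: 26 angelate acetonide
Product: 27 target CNP0130723.1, (1R,2S,3R,7S,10R)-2,3-dihydroxy-10-(2-hydroxypropan-2-yl)-3,7-dimethylcyclodecyl (Z)-2-methylbut-2-enoate
Conditions: AcOH/THF/H2O (3:1:1), 40 °C
Reagents that add atoms: none
Why: Mild acid-catalysed acetal hydrolysis opens the dioxolane under conditions in which the hindered conjugated ester, its Z-alkene and the two tertiary carbinols should persist and acyl migration should stay slow.

**Compound list**
1 | (S)-citronellal, (3S)-3,7-dimethyloct-6-enal | C[C@@H](CCC=C(C)C)CC=O | starting material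
2 | trimethyl phosphonoacetate | COC(=O)CP(=O)(OC)OC | starting material
3 | methyl (2E,5S)-5,9-dimethyldeca-2,8-dienoate | C[C@@H](CCC=C(C)C)C/C=C/C(=O)OC | intermediate
4 | methyl (5R)-5,9-dimethyldec-8-enoate | C[C@@H](CCC=C(C)C)CCCC(=O)OC | intermediate
5 | methyl (5R)-8-chloro-5,9-dimethyldec-9-enoate, both C8 epimers | C[C@@H](CCC(Cl)C(C)=C)CCCC(=O)OC | intermediate
6 | methyl (5S)-5,9-dimethyldec-9-enoate | C[C@@H](CCCC(C)=C)CCCC(=O)OC | intermediate
7 | (5S)-5,9-dimethyldec-9-enoic acid | C[C@@H](CCCC(C)=C)CCCC(=O)O | intermediate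
8 | (R)-4-benzyl-2-oxazolidinone | O=C1N[C@H](Cc2ccccc2)CO1 | starting material
9 | (5S)-5,9-dimethyldec-9-enoic pivalic anhydride | C[C@@H](CCCC(C)=C)CCCC(=O)OC(=O)C(C)(C)C | intermediate
10 | (4R)-4-benzyl-3-[(5S)-5,9-dimethyldec-9-enoyl]-1,3-oxazolidin-2-one | O=C1N(C(=O)CCC[C@@H](C)CCCC(C)=C)[C@H](Cc2ccccc2)CO1 | intermediate
11 | acrolein | C=CC=O | starting material
12 | dibutylboron (Z)-enolate of 10 | O=C1N(/C(OB(CCCC)CCCC)=C/CC[C@@H](C)CCCC(C)=C)[C@H](Cc2ccccc2)CO1 | intermediate
13 | dibutylboron aldolate of 14 | O=C1N(C(=O)[C@H](CC[C@@H](C)CCCC(C)=C)[C@@H](OB(CCCC)CCCC)C=C)[C@H](Cc2ccccc2)CO1 | intermediate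
14 | (4R)-4-benzyl-3-{(2R,5S)-2-[(1S)-1-hydroxyprop-2-en-1-yl]-5,9-dimethyldec-9-enoyl}-1,3-oxazolidin-2-one | O=C1N(C(=O)[C@H](CC[C@@H](C)CCCC(C)=C)[C@@H](O)C=C)[C@H](Cc2ccccc2)CO1 | intermediate
15 | methyl (2R,5S)-2-[(1S)-1-hydroxyprop-2-en-1-yl]-5,9-dimethyldec-9-enoate | COC(=O)[C@H](CC[C@@H](C)CCCC(C)=C)[C@@H](O)C=C | intermediate
16 | (3S,4R,7S)-4-(2-hydroxypropan-2-yl)-7,11-dimethyldodeca-1,11-dien-3-ol | CC(C)(O)[C@H](CC[C@@H](C)CCCC(C)=C)[C@@H](O)C=C | intermediate
17 | (5R,6S)-2,2-di-tert-butyl-5-[(3S)-3,7-dimethyloct-7-en-1-yl]-6-ethenyl-4,4-dimethyl-1,3,2-dioxasilinane | O3[C@@H](C=C)[C@H](C(C)(C)O[Si]3(C(C)(C)C)C(C)(C)C)CC[C@@H](C)CCCC(C)=C | intermediate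
18 | bis(1,2,4-trioxolane) of 17 | O3[C@@H](C4OOCO4)[C@H](C(C)(C)O[Si]3(C(C)(C)C)C(C)(C)C)CC[C@@H](C)CCCC5(C)OOCO5 | intermediate
19 | (4R,5R)-2,2-di-tert-butyl-6,6-dimethyl-5-[(3S)-3-methyl-7-oxooctyl]-1,3,2-dioxasilinane-4-carbaldehyde | O3[C@@H](C=O)[C@H](C(C)(C)O[Si]3(C(C)(C)C)C(C)(C)C)CC[C@@H](C)CCCC(C)=O | intermediate
20 | 4,5-bis(diiodosamarium) diolate of 21 | O3[C@@H]1[C@H](C(C)(C)O[Si]3(C(C)(C)C)C(C)(C)C)CC[C@@H](C)CCC[C@@](C)(O[Sm](I)I)[C@H]1O[Sm](I)I | intermediate
21 | (4R,5S,6R,7R,10S)-6,11-O-(di-tert-butylsilanediyl)germacrane-4,5,6,11-tetraol | O3[C@@H]1[C@H](C(C)(C)O[Si]3(C(C)(C)C)C(C)(C)C)CC[C@@H](C)CCC[C@@](C)(O)[C@H]1O | intermediate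
22 | 4,5-O-isopropylidene derivative of 21 | O3[C@@H]1[C@H](C(C)(C)O[Si]3(C(C)(C)C)C(C)(C)C)CC[C@@H](C)CCC[C@@](C)(OC2(C)C)[C@H]1O2 | intermediate
23 | (4R,5S,6R,7R,10S)-4,5-O-isopropylidenegermacrane-4,5,6,11-tetraol | O[C@@H]1[C@H](C(C)(C)O)CC[C@@H](C)CCC[C@@](C)(OC2(C)C)[C@H]1O2 | intermediate
24 | angelic acid, (Z)-2-methylbut-2-enoic acid | C/C=C(/C)C(=O)O | starting material
25 | angelic 2,4,6-trichlorobenzoic anhydride | C/C=C(/C)C(=O)OC(=O)c1c(Cl)cc(Cl)cc1Cl | intermediate
26 | 6-O-angeloyl-4,5-O-isopropylidene derivative (angelate of 23) | C/C=C(/C)C(=O)O[C@@H]1[C@H](C(C)(C)O)CC[C@@H](C)CCC[C@@](C)(OC2(C)C)[C@H]1O2 | intermediate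
27 | CNP0130723.1, (1R,2S,3R,7S,10R)-2,3-dihydroxy-10-(2-hydroxypropan-2-yl)-3,7-dimethylcyclodecyl (Z)-2-methylbut-2-enoate | C/C=C(/C)C(=O)O[C@@H]1[C@H](C(C)(C)O)CC[C@@H](C)CCC[C@@](C)(O)[C@H]1O | target

Total step count: 16. Longest linear sequence: 16 steps (1 to 27); compounds 2, 8, 11 and 24 are bought.

**Steps most likely to fail**

1. Step 12.
   - What may go wrong: the medium-ring closure may be too slow, so that intermolecular aldehyde coupling, plain reduction of the aldehyde or reductive loss of the C6 oxygen takes over. Facial selectivity at C4 or C5 may also be poor.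
   - Fallback: it sets out from bis-alkene 17, before the ozonolysis, and joins the same two carbons as a double bond.
   - Ring-closing metathesis of the vinyl and isopropenyl groups (second-generation Hoveyda–Grubbs catalyst, toluene, high dilution, 80 to 110 °C) should give the Z-configured C4=C5 cyclodecene silylene F1.
   - Syn-dihydroxylation with OsO4 (cat.) and N-methylmorpholine N-oxide, expected on the face opposite to the allylic C6–O bond, would then deliver the cis-diol. The route is rejoined at 21.

2. Step 15.
   - What may go wrong: acylation of the crowded C6 hydroxyl may be sluggish, and forcing conditions may cause Z-to-E isomerisation of the angeloyl group.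
   - Fallback: it sets out from 23 and builds the Z-alkene on the ester instead of transferring it.
   - Carbodiimide esterification with 2-[bis(2,2,2-trifluoroethoxy)phosphoryl]propanoic acid (DCC, 4-dimethylaminopyridine, CH2Cl2) should give the C6 phosphonopropionate ester F2; no alkene is present yet, so the nucleophilic catalyst is harmless here.
   - A Still–Gennari olefination (KN(SiMe3)2, one extra equivalent for the C11 hydroxyl, 18-crown-6, THF, −78 °C, then acetaldehyde) forms the Z-trisubstituted enoate. The route is rejoined at 26.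

3. Step 4.
   - What may go wrong: hydride delivery to the wrong allyl terminus, or later palladium hydride double-bond migration, would return the trisubstituted alkene, which is hard to separate.
   - Fallback: it sets out from 4 and replaces the isomerisation by cleavage and recoupling.
   - Ozonolysis with NaBH4 work-up should give methyl (5R)-8-hydroxy-5-methyloctanoate F3.
   - I2, PPh3 and imidazole convert it into methyl (5R)-8-iodo-5-methyloctanoate F4.
   - Copper-catalysed cross-coupling with isopropenylmagnesium bromide (Li2CuCl4 cat., THF, −20 to 0 °C) attaches C4 and C15 with the terminal alkene already in place. The route is rejoined at 6.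

**Further compounds**
F1 | step 12 | Z-C4=C5 cyclodecene with 6,11-O-di-tert-butylsilylene | C1C[C@@H](C)CCC/C(C)=C\[C@@H]2O[Si](C(C)(C)C)(C(C)(C)C)OC(C)(C)[C@H]12
F2 | step 15 | C6 2-[bis(2,2,2-trifluoroethoxy)phosphoryl]propanoate of 23 | CC(P(=O)(OCC(F)(F)F)OCC(F)(F)F)C(=O)O[C@@H]1[C@H](C(C)(C)O)CC[C@@H](C)CCC[C@@](C)(OC2(C)C)[C@H]1O2
F3 | step 4 | methyl (5R)-8-hydroxy-5-methyloctanoate | C[C@@H](CCCO)CCCC(=O)OC
F4 | step 4 | methyl (5R)-8-iodo-5-methyloctanoate | C[C@@H](CCCI)CCCC(=O)OC
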